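**Retrosynthesis**
- Micothiazole comes from Zn(Cu/Ag) Z-selective double semireduction of bis-alkyne **20**. **20** is the Sonogashira product of terminal alkyne **14** and vinyl bromide **19**.
- **14** comes from BF3-assisted acetylide opening of terminal epoxide **12**, which is made from diol **11** (acetonide **10**). The epoxide is the only ring formed in the route. The thiazole and the dioxolane are pre-existing.
- Key disconnection: the thiazole C2–C(CH3)2 quaternary bond is made by a photochemical Minisci reaction of thiazole **9** with the tertiary radical from alcohol **3** (via oxalate **6**).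
- **3** comes from (R)-glycerate acetonide **1** and MeMgBr. Ester **1** carries the single carbinol stereocentre unchanged to the target.
- **9** comes from 4-(chloromethyl)thiazole and pent-1-en-4-yne. **19** comes from 3-bromobut-3-en-1-ol.

Assumption: the (R)-glycerate ester (D-mannitol-derived), 4-(chloromethyl)thiazole·HCl, pent-1-en-4-yne and 3-bromobut-3-en-1-ol are purchasable.

**Step 1**
Reactants: **1** methyl (4R)-2,2-dimethyl-1,3-dioxolane-4-carboxylate; **2** methylmagnesium bromide
Product: **3** 2-[(4R)-2,2-dimethyl-1,3-dioxolan-4-yl]propan-2-ol
Conditions: **2** (3.5 equiv), Et2O/THF, 0 °C → rt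
Reagents that add atoms: MeMgBr, C[Mg]Br (two CH3 groups)
Why: Double Grignard addition to the ester, via the methyl ketone, gives the tertiary alcohol. The acetonide is stable, and the α-stereocentre is not touched, so it is retained (R).

**Step 2**
Reactants: **3**; **4** oxalyl chloride; **5** N-hydroxyphthalimide
Product: **6** 2-[(4R)-2,2-dimethyl-1,3-dioxolan-4-yl]propan-2-yl 1,3-dioxoisoindolin-2-yl oxalate
Conditions: **4** (2 equiv), 2,6-lutidine, CH2Cl2, 0 °C; concentrate; then **5**, pyridine, CH2Cl2, 0 °C → rt
Reagents that add atoms: oxalyl chloride, ClC(=O)C(=O)Cl; N-hydroxyphthalimide, O=C1c2ccccc2C(=O)N1O (both retained as the oxalate ester)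
Why: Tertiary alcohols convert to N-phthalimidoyl oxalates via the chlorooxalate (Overman-type activation). Lutidine buffers the HCl so the acetonide survives. The stereocentre is not involved.

**Step 3**
Reactants: **7** 4-(chloromethyl)thiazole hydrochloride; **8** pent-1-en-4-yne
Product: **9** 4-(hex-5-en-2-yn-1-yl)thiazole
Conditions: **8** (3 equiv) + EtMgBr (3 equiv), THF, 0 °C; then CuI (10 mol %), **7**, 0 °C → rt
Reagents that add atoms: none
Why: Cu-catalysed SN2 coupling of an alkynyl Grignard with a heteroarylmethyl chloride. One equivalent of the Grignard neutralises the HCl salt, and the C2–H of the thiazole is left free for the Minisci step.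

**Step 4**
Reactants: **6**; **9**
Product: **10** 2-{2-[(4S)-2,2-dimethyl-1,3-dioxolan-4-yl]propan-2-yl}-4-(hex-5-en-2-yn-1-yl)thiazole
Conditions: **6** (1.5 equiv), **9** (1 equiv), 4CzIPN (2 mol %), Hantzsch ester (10 mol %, initiator), TFA (1.2 equiv), DMSO, blue LEDs (450 nm), 25 °C, 16 h
Reagents that add atoms: none (the tertiary alkyl group comes from **6**; phthalimide and 2 CO2 are lost)
Why: Proposed new method: redox-neutral photocatalytic tert-alkylation of the unblocked C2–H of a simple 4-alkylthiazole that carries an internal alkyne and a terminal alkene. The tertiary radical is stereodefined and β,β′-dioxygenated. The acceptor is the thiazolium trifluoroacetate.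
- Mechanism: excited 4CzIPN (or its Hantzsch-ester-reduced form) reduces **6**. The phthalimidoyl oxalate fragments to phthalimide anion and an alkoxy-oxalyl radical, which loses 2 CO2 to give the nucleophilic tertiary radical •C(CH3)2–CH(O–)CH2O–. The radical adds to C2, the most electron-poor position of the thiazolium. The σ-adduct loses H+, and the resulting strongly reducing radical reduces another molecule of **6** (chain) while rearomatising.
- Stereochemistry: the radical centre is adjacent to, not at, the stereocentre, and there is no β-leaving group, so the stereocentre is retained. The descriptor changes from R to S only because CIP priorities change.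
- Closest known reaction: tertiary-oxalate radical generation combined with decarboxylative Minisci alkylation of N-acyloxyphthalimides on pyridines, quinolines and benzothiazoles.

**Step 5**
Reactants: **10**
Product: **11** (2S)-3-[4-(hex-5-en-2-yn-1-yl)thiazol-2-yl]-3-methylbutane-1,2-diol
Conditions: 2 M HCl (aq), THF, 50 °C, 4 h; then NaHCO3
Reagents that add atoms: none
Why: Acid hydrolysis of the 1,3-dioxolane (acetonide) releases the diol. The alkyne, alkene and thiazole are inert to these conditions, and the stereocentre is not involved.

**Step 6**
Reactants: **11**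
Product: **12** 2-{2-[(2S)-oxiran-2-yl]propan-2-yl}-4-(hex-5-en-2-yn-1-yl)thiazole
Conditions: NaH (2.2 equiv), THF, 0 °C; then TsCl (1.05 equiv), 0 °C → rt
Reagents that add atoms: none (TsCl leaves as TsO–)
Why: The primary alkoxide is tosylated, and the secondary alkoxide closes onto the primary carbon (3-exo-tet) to give the epoxide. Pre-forming the alkoxide favours epoxide closure over N-alkylation of the thiazole. The C–O bond at the stereocentre is never broken, so configuration is retained.

**Step 7**
Reactants: **12**; **13** trimethylsilylacetylene
Product: **14** (3R)-2-[4-(hex-5-en-2-yn-1-yl)thiazol-2-yl]-2-methylhex-5-yn-3-ol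
Conditions: **13** (2.5 equiv), n-BuLi (2.4 equiv), THF, −78 °C; BF3·OEt2 (2.5 equiv); add **12**, −78 → −40 °C; then K2CO3, MeOH, rt
Reagents that add atoms: trimethylsilylacetylene, C#C[Si](C)(C)C (the C≡CH unit is retained after desilylation)
Why: BF3-promoted opening of a terminal epoxide by lithium acetylide (Yamaguchi conditions) attacks the unhindered CH2. Excess BF3 also masks the thiazole nitrogen. Configuration is retained, giving (3R), the target's carbinol configuration.

**Step 8**
Reactants: **15** 3-bromobut-3-en-1-ol; **16** diphenyl phosphorazidate (DPPA)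
Product: **17** 2-bromo-4-azidobut-1-ene
Conditions: PPh3, DIAD, **16**, THF, 0 °C → rt (keep in solution; do not concentrate to dryness)
Reagents that add atoms: DPPA, [N-]=[N+]=NP(=O)(Oc1ccccc1)Oc1ccccc1 (provides N3)
Why: Mitsunobu azidation of a primary alcohol. The vinyl bromide is unaffected.

**Step 9**
Reactants: **17**; **18** methyl chloroformate
Product: **19** methyl (3-bromobut-3-en-1-yl)carbamate
Conditions: PPh3, THF, rt; H2O, 50 °C; then **18**, NaHCO3 (aq), 0 °C
Reagents that add atoms: methyl chloroformate, COC(=O)Cl (provides CO2Me)
Why: Staudinger reduction to the amine, then Schotten–Baumann carbamoylation. The vinyl bromide survives.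

**Step 10**
Reactants: **14**; **19**
Product: **20** methyl N-[(7R)-8-[4-(hex-5-en-2-yn-1-yl)-1,3-thiazol-2-yl]-7-hydroxy-8-methyl-3-methylidenenon-4-yn-1-yl]carbamate
Conditions: Pd(PPh3)4 (5 mol %), CuI (10 mol %), Et3N, THF, 40 °C
Reagents that add atoms: none
Why: Sonogashira coupling of the terminal alkyne with the 2-bromo-1-alkene gives the 2-substituted 1,3-enyne. The free OH, carbamate, thiazole, internal alkyne and terminal alkene are tolerated, and the carbinol stereocentre is untouched.

**Step 11**
Reactants: **20**
Product: **21** micothiazole, methyl N-[(4Z,7R)-8-{4-[(2Z)-hexa-2,5-dien-1-yl]-1,3-thiazol-2-yl}-7-hydroxy-8-methyl-3-methylidenenon-4-en-1-yl]carbamate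
Conditions: Zn dust activated with Cu(OAc)2/AgNO3, MeOH–H2O (1:1), rt, 24 h
Reagents that add atoms: none (H only)
Why: Boland-type Zn(Cu/Ag) syn-transfer semireduction converts both internal alkynes to Z-alkenes. The terminal and 1,1-disubstituted alkenes, thiazole, carbamate and carbinol are untouched.

**Compound list**
1 | methyl (4R)-2,2-dimethyl-1,3-dioxolane-4-carboxylate | COC(=O)[C@H]1COC(C)(C)O1 | starting material
2 | methylmagnesium bromide | C[Mg]Br | starting material
3 | 2-[(4R)-2,2-dimethyl-1,3-dioxolan-4-yl]propan-2-ol | CC(C)(O)[C@H]1COC(C)(C)O1 | intermediate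
4 | oxalyl chloride | ClC(=O)C(=O)Cl | starting material
5 | N-hydroxyphthalimide | O=C1c2ccccc2C(=O)N1O | starting material
6 | tertiary N-phthalimidoyl oxalate of 3 | CC(C)(OC(=O)C(=O)ON1C(=O)c2ccccc2C1=O)[C@H]1COC(C)(C)O1 | intermediate
7 | 4-(chloromethyl)thiazole hydrochloride | ClCc1cscn1.Cl | starting material
8 | pent-1-en-4-yne | C#CCC=C | starting material
9 | 4-(hex-5-en-2-yn-1-yl)thiazole | C=CCC#CCc1cscn1 | intermediate
10 | acetonide–thiazole (Minisci product) | CC(C)(c1nc(CC#CCC=C)cs1)[C@H]1COC(C)(C)O1 | intermediate
11 | diol | CC(C)(c1nc(CC#CCC=C)cs1)[C@H](O)CO | intermediate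
12 | terminal epoxide | CC(C)(c1nc(CC#CCC=C)cs1)[C@H]1CO1 | intermediate
13 | trimethylsilylacetylene | C#C[Si](C)(C)C | starting material
14 | homopropargylic alcohol | CC(C)(c1nc(CC#CCC=C)cs1)[C@H](O)CC#C | intermediate
15 | 3-bromobut-3-en-1-ol | C=C(Br)CCO | starting material
16 | diphenyl phosphorazidate | [N-]=[N+]=NP(=O)(Oc1ccccc1)Oc1ccccc1 | starting material
17 | 2-bromo-4-azidobut-1-ene | C=C(Br)CCN=[N+]=[N-] | intermediate
18 | methyl chloroformate | COC(=O)Cl | starting material
19 | methyl (3-bromobut-3-en-1-yl)carbamate | C=C(Br)CCNC(=O)OC | intermediate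
20 | bis-alkyne enyne | CC(C)(c1nc(CC#CCC=C)cs1)[C@H](O)CC#CC(=C)CCNC(=O)OC | intermediate
21 | micothiazole | C=CC/C=C\Cc1csc(C(C)(C)[C@H](O)C/C=C\C(=C)CCNC(=O)OC)n1 | target

**Totals**
- Total steps: 11 (including the two parallel fragment branches, Steps 3 and 8–9).
- Longest linear sequence: 8 steps (Steps 1, 2, 4, 5, 6, 7, 10, 11).

**Three steps most likely to fail**
1. **Step 4 (photochemical Minisci; the proposed new step).**
   - Risks: C2 versus C5 selectivity on the thiazole, hindered quaternary-centre formation, loss of the acetonide under TFA, and H-atom capture of the tertiary radical.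
   - Fallback (known chemistry): Ni-catalysed reductive or metallaphotoredox cross-coupling of the same tertiary radical, from oxalate **6**, with 2-bromo-4-(hex-5-en-2-yn-1-yl)thiazole. The bromothiazole is made from commercial 2-bromo-4-(bromomethyl)thiazole as in Step 3. This forms the C2–C(CH3)2 bond with unambiguous regiochemistry.
2. **Step 7 (BF3-mediated epoxide opening).**
   - Risks: thiazole N coordination or intramolecular attack, and deprotonation of the doubly activated CH2 between the thiazole and the alkyne.
   - Fallback: convert diol **11** to its cyclic sulfate (SOCl2, then RuCl3/NaIO4), open it at the primary carbon with lithium TMS-acetylide, and hydrolyse the sulfate ester (aq. H2SO4, then K2CO3/MeOH). This gives **14** without a Lewis-acid step or an epoxide.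
3. **Step 3 (Cu-catalysed heteroarylmethyl chloride alkynylation).**
   - Risks: the free-base chloromethylthiazole is unstable (self-quaternisation), and Grignard addition at the thiazole is possible.
   - Fallback: build **9** by Hantzsch synthesis from 1-bromo-oct-7-en-4-yn-2-one and thioformamide.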